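The target in these flasks comes from substrate fed into coupling partner, so I reckoned them by what becomes of each unit of partner.

common to all: substrate 0.045 M (fed, over 15 h); coupling partner 0.0495 M; time 20 h
- delta: temperature 80 °C
- beta: temperature 105 °C
- theta: temperature 130 °C

    crystals ⇌ target, rate k1*(cs1 - [target]) while solid is left; crystals form when [target] > cs1 (cs1 = 9.6 mM, k1 = 5.6 × 10⁻⁴ s⁻¹)
    substrate + 2 coupling partner → side product (k2 = 0.69 L² mol⁻² s⁻¹, Ea2 = 50.0 kJ mol⁻¹)
    substrate + coupling partner → target (k3 = 0.040 L mol⁻¹ s⁻¹, Ea3 = 79.0 kJ mol⁻¹)
    (constants at 80 °C)

* which of these there is most of at the end, counted by the substrate in it, delta (side product / substrate / target)
* which of these there is most of at the end, counted by the substrate in it, beta (side product / substrate / target)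
* which of these there is most of at the end, counted by the substrate in it, theta (side product / substrate / target)
* the largest of these amounts at the end, in percent of the substrate charged, delta
* the largest of these amounts at the end, in percent of the substrate charged, beta
* the largest of these amounts at the end, in percent of the substrate charged, theta

- target is meant together with its crystals
- two of one species on the left: rate k times its square, two consumed each time
- solid, in amounts per volume of the solution: crystals
- the constants hold at 80 °C; other temperatures follow from the activation energies

Bench note, written before the runs. The flask held partner at 1.10 of the substrate charge. In delta the half-life of substrate by the target step, at the charged partner level, was 0.097 h, far shorter than the feed, so I counted on the partner being consumed within the 20 h.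

Both steps are first order in substrate, so substrate cancels from their ratio. With b the fraction of partner still free, the target step takes the share 1/(1+σb) of partner consumed. Here σ, a selectivity factor, is the partner use of the side step over that of the target step at full charge. It came to 1.71 in delta, 0.889 in beta and 0.502 in theta, lower with heat because the target step has the larger activation energy.

I replaced the curve by its mean as b falls from 1 to nothing: the mean target share of the partner, φ = ln(1+σ)/σ. It gave 0.583 in delta, 0.715 in beta and 0.810 in theta. The share at b = 0.5 in delta is lower, 0.539, and gives target at 59.3%; the curve is not straight, so I kept the mean.

Target, as a fraction of the substrate charge, is then the partner charge over the substrate charge times φ: 64.1% in delta, 78.6% in beta and 89.1% in theta. By this reckoning theta needs 99.6% of its substrate, which makes partner the limiting reagent. In theta, neither the crystals nor the feed rate enters φ, so neither needs touching.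

The forecast named target, target and target, at 64% (60% to 67%) in delta, 79% (75% to 81%) in beta and 89% (85% to 91%) in theta, holding that “heat and a low partner level both favour target”.

The runs gave target as the largest amount: 64.1% in delta, 78.7% in beta and 89.1% in theta.

In theta, φ also gives the side product as the same charge ratio times (1−φ)/2, which is 10.4%; the run read 10.4%. The side step is the main reason for theta's shortfall: without it, target stood at 100% instead of 89.1%. In the neighbour of theta with 0.11 M of substrate, σ is unchanged, so φ gives target at 36.5% of that flask's substrate charge; that flask gave 36.5%, with 0% of its partner left.

All constants are invented; the result is computed.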